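**Strategy**

Eudesmane numbering is used throughout. The route rests on opening ring A between C4 and C5. The C3=C4 olefin carrying the C15 oxymethyl group, next to the trans ring fusion (C5–H, C10–CH3), is the footprint of a 2-alkynyl ether C3≡C4–C15 attacked at C4 by an E-configured C5=C10 olefin. A single cascade, catalysed by a chiral complex of monovalent gold, therefore turns an acyclic 1,5-enyne bearing a silyl dienol ether into the decalin: it closes ring A (C4–C5) and ring B (C9–C10), sets C5 and C10, and leaves a C7 acetyl enone. The acetyl group later becomes the acrylate ester; the coumarate is attached last.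

Key step: step 7

Remark: the enantiomer of the digold complex taken for the cascade is the one that gives the configuration drawn. DTBM-MeO-BIPHEP = 6,6′-dimethoxy-2,2′-bis[bis(3,5-di-tert-butyl-4-methoxyphenyl)phosphino]-1,1′-biphenyl. Compounds 9–11 are racemic at the carbon that becomes C7; this centre is planar in 12 and 13 and is set in step 8.

**Route**

Step 1
Reactants: 1 hexa-1,5-diyne
Product: 3 tert-butyl(hepta-2,6-diyn-1-yloxy)dimethylsilane, via lithium hepta-2,6-diyn-1-olate 2 (not isolated)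
Conditions: 1 (3 equiv), n-BuLi (1 equiv), THF, −78 °C; (CH2O)n, −78 °C to rt; then TBSCl, imidazole, DMF, rt
Reagents that add atoms: paraformaldehyde (as formaldehyde), C=O; tert-butyldimethylsilyl chloride, CC(C)(C)[Si](C)(C)Cl
Why: Mono-deprotonation of the diyne used in excess, addition of the acetylide to formaldehyde and O-silylation of the alkoxide in the same flask should give the mono-functionalised diyne (acetylide hydroxymethylation, silyl ether formation).

Step 2
Reactants: 3 tert-butyl(hepta-2,6-diyn-1-yloxy)dimethylsilane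
Product: 5 (2E)-8-{[tert-butyl(dimethyl)silyl]oxy}-3-methyloct-2-en-6-yn-1-ol, via alkenyldimethylalane 4 (not isolated)
Conditions: Me3Al (2 equiv), Cp2ZrCl2 (0.25 equiv), CH2Cl2, 0 °C to rt; then n-BuLi, THF, −78 °C; (CH2O)n, rt; aqueous potassium sodium tartrate
Reagents that add atoms: trimethylaluminium, C[Al](C)C; paraformaldehyde (as formaldehyde), C=O
Why: Negishi carboalumination adds CH3 and Al syn across the terminal alkyne (CH3 to the internal carbon), the internal alkyne reacting much more slowly, and the alkenylalanate adds to formaldehyde with retention, which fixes the E geometry of the later C5=C10 olefin.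

Step 3
Reactants: 5 (2E)-8-{[tert-butyl(dimethyl)silyl]oxy}-3-methyloct-2-en-6-yn-1-ol
Product: 6 {[(6E)-8-bromo-6-methyloct-6-en-2-yn-1-yl]oxy}(tert-butyl)dimethylsilane
Conditions: CBr4, PPh3, 2,6-lutidine, CH2Cl2, 0 °C
Reagents that add atoms: carbon tetrabromide, BrC(Br)(Br)Br
Why: Appel bromination of the primary allylic alcohol proceeds by SN2 displacement of the oxyphosphonium group, so neither allylic shift nor loss of olefin geometry is expected, and the buffered medium spares the silyl ether.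

Step 4
Reactants: 6 {[(6E)-8-bromo-6-methyloct-6-en-2-yn-1-yl]oxy}(tert-butyl)dimethylsilane; 7 methyl (2E)-but-2-enoate
Product: 9 methyl (4E)-10-{[tert-butyl(dimethyl)silyl]oxy}-2-ethenyl-5-methyldec-4-en-8-ynoate (racemic at C-2), via lithium dienolate 8 (not isolated)
Conditions: LDA, THF/DMPU, −78 °C, 7; then 6, −78 to −20 °C
Reagents that add atoms: none
Why: Deconjugative α-alkylation of the crotonate dienolate: the kinetic reaction at the α-carbon with the primary allylic bromide (SN2) should give the 2-vinyl ester, whose new centre is racemic and is planarised in step 6.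

Step 5
Reactants: 9 methyl (4E)-10-{[tert-butyl(dimethyl)silyl]oxy}-2-ethenyl-5-methyldec-4-en-8-ynoate
Product: 11 (5E)-11-{[tert-butyl(dimethyl)silyl]oxy}-3-ethenyl-6-methylundec-5-en-9-yn-2-one (racemic), via Weinreb amide 10 (not isolated)
Conditions: MeNHOMe·HCl, i-PrMgCl, THF, −20 °C; then MeMgBr, 0 °C; cold aqueous NH4Cl
Reagents that add atoms: methylmagnesium bromide, C[Mg]Br
Why: Aminolysis of the ester by the magnesium amide gives the Weinreb amide, whose chelated tetrahedral adduct with MeMgBr stops at the methyl ketone stage (Weinreb ketone synthesis); cold neutral work-up is chosen so that the C8=C9 bond does not move into conjugation.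

Step 6
Reactants: 11 (5E)-11-{[tert-butyl(dimethyl)silyl]oxy}-3-ethenyl-6-methylundec-5-en-9-yn-2-one
Product: 12 (5E)-2,11-bis{[tert-butyl(dimethyl)silyl]oxy}-3-ethenyl-6-methylundeca-2,5-dien-9-yne (mixture of 2E and 2Z)
Conditions: TBSOTf, Et3N, CH2Cl2, −78 to 0 °C
Reagents that add atoms: tert-butyldimethylsilyl trifluoromethanesulfonate, CC(C)(C)[Si](C)(C)OS(=O)(=O)C(F)(F)F
Why: Soft enolisation removes the most acidic proton, the one between the carbonyl and vinyl groups, and should give the linearly conjugated silyl dienol ether, the only conjugated isomer open to a β,γ-unsaturated ketone; the geometry of the new enol ether bond is immaterial.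

Step 7
Reactants: 12 (5E)-2,11-bis{[tert-butyl(dimethyl)silyl]oxy}-3-ethenyl-6-methylundeca-2,5-dien-9-yne
Product: 13 1-[(4aR,8aR)-8-({[tert-butyl(dimethyl)silyl]oxy}methyl)-4a-methyl-1,4,4a,5,6,8a-hexahydronaphthalen-2-yl]ethan-1-one
Conditions: (AuCl)2[DTBM-MeO-BIPHEP] (3 mol%, whichever enantiomer leads to the 4aR,8aR series), AgSbF6 (6 mol%), i-PrOH (1.5 equiv), toluene, −20 °C to rt
Reagents that add atoms: none
Why: The cationic gold centre binds the C3≡C4 alkyne and C5 of the E olefin attacks C4 anti to the metal (6-endo-dig closure of ring A; the 5-exo-dig alternative would be 5-endo-trig at the olefin and is geometrically disfavoured, and the C10 methyl group makes C10 the cationic terminus); the developing C10 cation is captured in the same chair–chair array by C9, the γ-terminus of the silyl dienol ether (6-endo-trig closure of ring B at the C8=C9 vinyl group), after which i-PrOH takes the silyl group and protonates the C3–Au bond. The closest known reaction types are the alkyne-initiated polycyclisations of 1,5-enynes under cationic gold or InBr3 catalysis and silyl enol ether-terminated cation–olefin cyclisations (vinylogous Mukaiyama-type capture). C5 and C10 are set relative to each other by anti addition across the E-C5=C10 olefin (Stork–Eschenmoser geometry, fixed in step 2), which should give the trans fusion, and in the absolute sense by the chiral bisphosphine on gold, which selects the olefin face that bonds to C4. The step needs γ- and not α-attack of the dienol ether, secured because α-attack at C7 would close a four-membered ring, and it needs the propargylic oxygen group to stay in place, for which a silyl ether and not an ester was chosen. C7 is planar in 13 and is set in step 8.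

Step 8
Reactants: 13 1-[(4aR,8aR)-8-({[tert-butyl(dimethyl)silyl]oxy}methyl)-4a-methyl-1,4,4a,5,6,8a-hexahydronaphthalen-2-yl]ethan-1-one
Product: 15 1-[(2R,4aR,8aR)-8-({[tert-butyl(dimethyl)silyl]oxy}methyl)-4a-methyl-1,2,3,4,4a,5,6,8a-octahydronaphthalen-2-yl]ethan-1-one, via triethylsilyl enol ether 14 (not isolated)
Conditions: Et3SiH, RhCl(PPh3)3 (2 mol%), toluene, 50 °C; then K2CO3, MeOH, rt
Reagents that add atoms: none
Why: Rhodium-catalysed 1,4-hydrosilylation reduces only the enone, and methanolysis of the silyl enol ether followed by base equilibration should place the acetyl group equatorial (7R, cis to the C10 methyl group), so C7 is set under thermodynamic control; a minor axial epimer would be removed and re-equilibrated.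

Step 9
Reactants: 15 1-[(2R,4aR,8aR)-8-({[tert-butyl(dimethyl)silyl]oxy}methyl)-4a-methyl-1,2,3,4,4a,5,6,8a-octahydronaphthalen-2-yl]ethan-1-one
Product: 17 1-[(2R,4aR,8aR)-8-({[tert-butyl(dimethyl)silyl]oxy}methyl)-4a-methyl-1,2,3,4,4a,5,6,8a-octahydronaphthalen-2-yl]ethenyl trifluoromethanesulfonate, via potassium enolate 16 (not isolated)
Conditions: KHMDS, THF, −78 °C; then PhNTf2, −78 to 0 °C
Reagents that add atoms: N-phenylbis(trifluoromethanesulfonimide), O=S(=O)(N(c1ccccc1)S(=O)(=O)C(F)(F)F)C(F)(F)F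
Why: The hindered amide base removes a methyl proton under kinetic control and not the tertiary C7–H, so O-triflation gives the terminal enol triflate and C7 is not touched.

Step 10
Reactants: 17 1-[(2R,4aR,8aR)-8-({[tert-butyl(dimethyl)silyl]oxy}methyl)-4a-methyl-1,2,3,4,4a,5,6,8a-octahydronaphthalen-2-yl]ethenyl trifluoromethanesulfonate
Product: 18 methyl 2-[(2R,4aR,8aR)-8-({[tert-butyl(dimethyl)silyl]oxy}methyl)-4a-methyl-1,2,3,4,4a,5,6,8a-octahydronaphthalen-2-yl]prop-2-enoate
Conditions: Pd(OAc)2 (5 mol%), PPh3 (10 mol%), Et3N, CO (1 atm), MeOH/DMF, rt to 50 °C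
Reagents that add atoms: carbon monoxide, [C-]#[O+]; methanol, CO
Why: Oxidative addition of zerovalent palladium to the enol triflate, CO insertion and methanolysis of the acylpalladium species (carbonylative coupling) should give the 2-substituted acrylate directly.

Step 11
Reactants: 18 methyl 2-[(2R,4aR,8aR)-8-({[tert-butyl(dimethyl)silyl]oxy}methyl)-4a-methyl-1,2,3,4,4a,5,6,8a-octahydronaphthalen-2-yl]prop-2-enoate
Product: 19 methyl 2-[(2R,4aR,8aR)-8-(hydroxymethyl)-4a-methyl-1,2,3,4,4a,5,6,8a-octahydronaphthalen-2-yl]prop-2-enoate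
Conditions: HF·pyridine, THF/pyridine, 0 °C to rt
Reagents that add atoms: none
Why: Buffered fluoride cleaves the primary allylic silyl ether (desilylation) under conditions that leave the acrylate and both olefins alone.

Step 12
Reactants: 19 methyl 2-[(2R,4aR,8aR)-8-(hydroxymethyl)-4a-methyl-1,2,3,4,4a,5,6,8a-octahydronaphthalen-2-yl]prop-2-enoate; 20 (2E)-3-(4-hydroxyphenyl)prop-2-enoic acid
Product: 21 methyl 2-[(2R,4aR,8aR)-8-({[(2E)-3-(4-hydroxyphenyl)prop-2-enoyl]oxy}methyl)-4a-methyl-1,2,3,4,4a,5,6,8a-octahydronaphthalen-2-yl]prop-2-enoate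
Conditions: PPh3, DIAD (betaine preformed), THF, 0 °C to rt
Reagents that add atoms: none
Why: In the Mitsunobu esterification the carboxylic acid, far more acidic than the phenol, is the species that is deprotonated and alkylated by the alkoxyphosphonium ion, and the primary allylic carbon should react by direct SN2, so the phenol needs no protection.

**Compound list**

1 | hexa-1,5-diyne | C#CCCC#C | starting material
2 | lithium hepta-2,6-diyn-1-olate | [Li+].[O-]CC#CCCC#C | intermediate
3 | tert-butyl(hepta-2,6-diyn-1-yloxy)dimethylsilane | C#CCCC#CCO[Si](C)(C)C(C)(C)C | intermediate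
4 | [(1E)-7-{[tert-butyl(dimethyl)silyl]oxy}-2-methylhept-1-en-5-yn-1-yl]dimethylalumane | C[Al](C)/C=C(C)/CCC#CCO[Si](C)(C)C(C)(C)C | intermediate
5 | (2E)-8-{[tert-butyl(dimethyl)silyl]oxy}-3-methyloct-2-en-6-yn-1-ol | OC/C=C(C)/CCC#CCO[Si](C)(C)C(C)(C)C | intermediate
6 | {[(6E)-8-bromo-6-methyloct-6-en-2-yn-1-yl]oxy}(tert-butyl)dimethylsilane | BrC/C=C(C)/CCC#CCO[Si](C)(C)C(C)(C)C | intermediate
7 | methyl (2E)-but-2-enoate (methyl crotonate) | C/C=C/C(=O)OC | starting material
8 | lithium 1-methoxybuta-1,3-dien-1-olate | [Li+].[O-]C(OC)=CC=C | intermediate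
9 | methyl (4E)-10-{[tert-butyl(dimethyl)silyl]oxy}-2-ethenyl-5-methyldec-4-en-8-ynoate (racemic) | C=CC(C/C=C(C)/CCC#CCO[Si](C)(C)C(C)(C)C)C(=O)OC | intermediate
10 | (4E)-10-{[tert-butyl(dimethyl)silyl]oxy}-2-ethenyl-N-methoxy-N,5-dimethyldec-4-en-8-ynamide (racemic) | C=CC(C/C=C(C)/CCC#CCO[Si](C)(C)C(C)(C)C)C(=O)N(C)OC | intermediate
11 | (5E)-11-{[tert-butyl(dimethyl)silyl]oxy}-3-ethenyl-6-methylundec-5-en-9-yn-2-one (racemic) | C=CC(C/C=C(C)/CCC#CCO[Si](C)(C)C(C)(C)C)C(C)=O | intermediate
12 | (5E)-2,11-bis{[tert-butyl(dimethyl)silyl]oxy}-3-ethenyl-6-methylundeca-2,5-dien-9-yne (2E/2Z mixture) | C=CC(C/C=C(C)/CCC#CCO[Si](C)(C)C(C)(C)C)=C(C)O[Si](C)(C)C(C)(C)C | intermediate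
13 | 1-[(4aR,8aR)-8-({[tert-butyl(dimethyl)silyl]oxy}methyl)-4a-methyl-1,4,4a,5,6,8a-hexahydronaphthalen-2-yl]ethan-1-one | CC(=O)C1=CC[C@@]2(C)CCC=C(CO[Si](C)(C)C(C)(C)C)[C@@H]2C1 | intermediate
14 | tert-butyl(dimethyl)({(4aR,8aR)-4a-methyl-7-[1-(triethylsilyloxy)ethylidene]-3,4,4a,5,6,7,8,8a-octahydronaphthalen-1-yl}methoxy)silane (triethylsilyl enol ether of 15) | CC(O[Si](CC)(CC)CC)=C1CC[C@@]2(C)CCC=C(CO[Si](C)(C)C(C)(C)C)[C@@H]2C1 | intermediate
15 | 1-[(2R,4aR,8aR)-8-({[tert-butyl(dimethyl)silyl]oxy}methyl)-4a-methyl-1,2,3,4,4a,5,6,8a-octahydronaphthalen-2-yl]ethan-1-one | CC(=O)[C@@H]1CC[C@@]2(C)CCC=C(CO[Si](C)(C)C(C)(C)C)[C@@H]2C1 | intermediate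
16 | potassium 1-[(2R,4aR,8aR)-8-({[tert-butyl(dimethyl)silyl]oxy}methyl)-4a-methyl-1,2,3,4,4a,5,6,8a-octahydronaphthalen-2-yl]ethen-1-olate | [K+].C=C([O-])[C@@H]1CC[C@@]2(C)CCC=C(CO[Si](C)(C)C(C)(C)C)[C@@H]2C1 | intermediate
17 | 1-[(2R,4aR,8aR)-8-({[tert-butyl(dimethyl)silyl]oxy}methyl)-4a-methyl-1,2,3,4,4a,5,6,8a-octahydronaphthalen-2-yl]ethenyl trifluoromethanesulfonate | C=C(OS(=O)(=O)C(F)(F)F)[C@@H]1CC[C@@]2(C)CCC=C(CO[Si](C)(C)C(C)(C)C)[C@@H]2C1 | intermediate
18 | methyl 2-[(2R,4aR,8aR)-8-({[tert-butyl(dimethyl)silyl]oxy}methyl)-4a-methyl-1,2,3,4,4a,5,6,8a-octahydronaphthalen-2-yl]prop-2-enoate | C=C(C(=O)OC)[C@@H]1CC[C@@]2(C)CCC=C(CO[Si](C)(C)C(C)(C)C)[C@@H]2C1 | intermediate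
19 | methyl 2-[(2R,4aR,8aR)-8-(hydroxymethyl)-4a-methyl-1,2,3,4,4a,5,6,8a-octahydronaphthalen-2-yl]prop-2-enoate | C=C(C(=O)OC)[C@@H]1CC[C@@]2(C)CCC=C(CO)[C@@H]2C1 | intermediate
20 | (2E)-3-(4-hydroxyphenyl)prop-2-enoic acid (p-coumaric acid) | OC(=O)/C=C/c1ccc(O)cc1 | starting material
21 | methyl 2-[(2R,4aR,8aR)-8-({[(2E)-3-(4-hydroxyphenyl)prop-2-enoyl]oxy}methyl)-4a-methyl-1,2,3,4,4a,5,6,8a-octahydronaphthalen-2-yl]prop-2-enoate | C=C(C(=O)OC)[C@@H]1CC[C@@]2(C)CCC=C(COC(=O)/C=C/c3ccc(O)cc3)[C@@H]2C1 | target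

**Step count**

Total step count: 12. Longest linear sequence: 12 steps, from 1 to 21 (7 and 20 are bought).

**Steps most likely to fail**

1. Step 7. What may go wrong: weak discrimination between the two faces of the C5=C10 olefin in its attack on the gold-bound internal alkyne, so that the enantiomeric purity of 13 is low. The fallback replaces catalyst control by a resolution. Setting out from 12, the cascade is run with the achiral complex Ph3PAuNTf2 under the same protocol and should give 13 together with its mirror image, 1-[(4aS,8aS)-8-({[tert-butyl(dimethyl)silyl]oxy}methyl)-4a-methyl-1,4,4a,5,6,8a-hexahydronaphthalen-2-yl]ethan-1-one F1. CBS reduction of the mixture ((S)-2-methyl-CBS-oxazaborolidine, catecholborane, −78 °C) should turn both enantiomers into (1R)-configured allylic alcohols, which are diastereomers: (1R)-1-[(4aR,8aR)-8-({[tert-butyl(dimethyl)silyl]oxy}methyl)-4a-methyl-1,4,4a,5,6,8a-hexahydronaphthalen-2-yl]ethan-1-ol F2 and (1R)-1-[(4aS,8aS)-8-({[tert-butyl(dimethyl)silyl]oxy}methyl)-4a-methyl-1,4,4a,5,6,8a-hexahydronaphthalen-2-yl]ethan-1-ol F3. After chromatographic separation F2 is oxidised with MnO2, and the route is rejoined at 13.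

2. Step 6. What may go wrong: migration of the C8=C9 double bond of 11 into conjugation before or during silylation, followed by enolisation toward the methyl group, which would give the cross-conjugated 2-siloxydiene and, in the cascade, the wrong ring. The fallback uses the ester and not the ketone as the enol component. Setting out from 9, whose single α-hydrogen leaves no regiochemical choice, LDA and TBSCl (THF/DMPU, −78 °C) give the vinylogous silyl ketene acetal tert-butyl{[(4E)-10-{[tert-butyl(dimethyl)silyl]oxy}-2-ethenyl-1-methoxy-5-methyldeca-1,4-dien-8-yn-1-yl]oxy}dimethylsilane F4. The gold cascade of step 7 applied to F4 should give methyl (4aR,8aR)-8-({[tert-butyl(dimethyl)silyl]oxy}methyl)-4a-methyl-1,4,4a,5,6,8a-hexahydronaphthalene-2-carboxylate F5. Conjugate reduction with Mg in MeOH and equilibration with NaOMe should give the equatorial ester methyl (2R,4aR,8aR)-8-({[tert-butyl(dimethyl)silyl]oxy}methyl)-4a-methyl-1,2,3,4,4a,5,6,8a-octahydronaphthalene-2-carboxylate F6. The protocol of step 5 converts F6, by way of (2R,4aR,8aR)-8-({[tert-butyl(dimethyl)silyl]oxy}methyl)-N-methoxy-N,4a-dimethyl-1,2,3,4,4a,5,6,8a-octahydronaphthalene-2-carboxamide F7, into the methyl ketone, and the route is rejoined at 15.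

3. Step 12. What may go wrong: competing alkylation of the free phenol oxygen (aryl ether and oligomer formation) and allylic transposition at C15. The fallback acylates the alcohol with an activated, phenol-protected acid and no longer alkylates the carboxylate. Setting out from 20, double silylation (TBSCl, imidazole, DMF) gives tert-butyl(dimethyl)silyl (2E)-3-(4-{[tert-butyl(dimethyl)silyl]oxy}phenyl)prop-2-enoate F8, whose silyl ester alone is cleaved with K2CO3 in aqueous MeOH to give (2E)-3-(4-{[tert-butyl(dimethyl)silyl]oxy}phenyl)prop-2-enoic acid F9. Carbodiimide coupling of F9 with 19 (EDC·HCl, DMAP, CH2Cl2) should give methyl 2-[(2R,4aR,8aR)-8-({[(2E)-3-(4-{[tert-butyl(dimethyl)silyl]oxy}phenyl)prop-2-enoyl]oxy}methyl)-4a-methyl-1,2,3,4,4a,5,6,8a-octahydronaphthalen-2-yl]prop-2-enoate F10, and brief treatment with TBAF/AcOH in THF at 0 °C releases the phenol, which rejoins the route at 21.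

**Further compounds**

F1 | step 7 | 1-[(4aS,8aS)-8-({[tert-butyl(dimethyl)silyl]oxy}methyl)-4a-methyl-1,4,4a,5,6,8a-hexahydronaphthalen-2-yl]ethan-1-one | CC(=O)C1=CC[C@]2(C)CCC=C(CO[Si](C)(C)C(C)(C)C)[C@H]2C1
F2 | step 7 | (1R)-1-[(4aR,8aR)-8-({[tert-butyl(dimethyl)silyl]oxy}methyl)-4a-methyl-1,4,4a,5,6,8a-hexahydronaphthalen-2-yl]ethan-1-ol | C[C@@H](O)C1=CC[C@@]2(C)CCC=C(CO[Si](C)(C)C(C)(C)C)[C@@H]2C1
F3 | step 7 | (1R)-1-[(4aS,8aS)-8-({[tert-butyl(dimethyl)silyl]oxy}methyl)-4a-methyl-1,4,4a,5,6,8a-hexahydronaphthalen-2-yl]ethan-1-ol | C[C@@H](O)C1=CC[C@]2(C)CCC=C(CO[Si](C)(C)C(C)(C)C)[C@H]2C1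
F4 | step 6 | tert-butyl{[(4E)-10-{[tert-butyl(dimethyl)silyl]oxy}-2-ethenyl-1-methoxy-5-methyldeca-1,4-dien-8-yn-1-yl]oxy}dimethylsilane | C=CC(C/C=C(C)/CCC#CCO[Si](C)(C)C(C)(C)C)=C(OC)O[Si](C)(C)C(C)(C)C
F5 | step 6 | methyl (4aR,8aR)-8-({[tert-butyl(dimethyl)silyl]oxy}methyl)-4a-methyl-1,4,4a,5,6,8a-hexahydronaphthalene-2-carboxylate | COC(=O)C1=CC[C@@]2(C)CCC=C(CO[Si](C)(C)C(C)(C)C)[C@@H]2C1
F6 | step 6 | methyl (2R,4aR,8aR)-8-({[tert-butyl(dimethyl)silyl]oxy}methyl)-4a-methyl-1,2,3,4,4a,5,6,8a-octahydronaphthalene-2-carboxylate | COC(=O)[C@@H]1CC[C@@]2(C)CCC=C(CO[Si](C)(C)C(C)(C)C)[C@@H]2C1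
F7 | step 6 | (2R,4aR,8aR)-8-({[tert-butyl(dimethyl)silyl]oxy}methyl)-N-methoxy-N,4a-dimethyl-1,2,3,4,4a,5,6,8a-octahydronaphthalene-2-carboxamide | CON(C)C(=O)[C@@H]1CC[C@@]2(C)CCC=C(CO[Si](C)(C)C(C)(C)C)[C@@H]2C1
F8 | step 12 | tert-butyl(dimethyl)silyl (2E)-3-(4-{[tert-butyl(dimethyl)silyl]oxy}phenyl)prop-2-enoate | CC(C)(C)[Si](C)(C)OC(=O)/C=C/c1ccc(O[Si](C)(C)C(C)(C)C)cc1
F9 | step 12 | (2E)-3-(4-{[tert-butyl(dimethyl)silyl]oxy}phenyl)prop-2-enoic acid | OC(=O)/C=C/c1ccc(O[Si](C)(C)C(C)(C)C)cc1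
F10 | step 12 | methyl 2-[(2R,4aR,8aR)-8-({[(2E)-3-(4-{[tert-butyl(dimethyl)silyl]oxy}phenyl)prop-2-enoyl]oxy}methyl)-4a-methyl-1,2,3,4,4a,5,6,8a-octahydronaphthalen-2-yl]prop-2-enoate | C=C(C(=O)OC)[C@@H]1CC[C@@]2(C)CCC=C(COC(=O)/C=C/c3ccc(O[Si](C)(C)C(C)(C)C)cc3)[C@@H]2C1
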